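**Plan**
- Target: 32-dotriacontanolide (oxacyclotritriacontan-2-one), a single 33-membered ring. Locants follow the hydroxy acid: C1 is the lactone carbonyl, C2–C32 are the 31 CH2 groups, and C32 carries the ring oxygen.
- Retrosynthetic cuts, in order: the ring C4–C5 CH2–CH2 bond; the acyl C1–O ester bond (C1–C4 becomes but-3-enoic acid); the C18–C19 bond at the centre of the C5–C32 chain (two C14 halves).
- Forward: a crossed Kolbe coupling joins the two C14 halves to the C28 ω-bromo alcohol; esterification attaches the C4 unit; hydroboration at C4 and palladium-catalysed sp3–sp3 coupling with the C5 bromide close the ring and give the saturated lactone directly.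
- Enabling feature: the ring is one unbranched, strain-free run of 31 methylenes between C1 and the ring oxygen. C4 and C5 are therefore both unhindered primary carbons; C4 is the terminus of a four-carbon butenoate (nucleophilic after hydroboration) and C5 is the primary bromide terminus of a chain that is C14 + C14.
- Stereochemistry: the target has no stereocentre and no ring alkene is carried, so nothing has to be set.

Key step: step 3

Remark: the SMILES is read as a ring of 32 carbons and one oxygen (C32H62O2, 31 ring CH2 groups); the ω-substituted C15 acids 1 and 2 and acid 4 are taken as catalogue chemicals.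

**Step 1**
Reactants: 1 15-hydroxypentadecanoic acid; 2 15-bromopentadecanoic acid
Product: 3 28-bromooctacosan-1-ol
Conditions: platinum anode and cathode, undivided cell, NaOMe (0.1 equiv), MeOH with a hexane co-phase, 45 °C, constant current; 1 in threefold excess
Reagents that add atoms: none
Why: Crossed Kolbe electrolysis: anodic decarboxylation of both carboxylates gives the primary radicals •(CH2)14OH and •(CH2)14Br, which should combine at the electrode; the remote OH and Br are tolerated, the excess of 1 steers 2 into the cross product, and the diol and dibromide homodimers differ enough in polarity to be removed.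

**Step 2**
Reactants: 3 28-bromooctacosan-1-ol; 4 but-3-enoic acid
Product: 5 28-bromooctacosyl but-3-enoate
Conditions: DCC (1.3 equiv), DMAP (5 mol%), CH2Cl2–THF, 0 °C to rt
Reagents that add atoms: none
Why: Steglich esterification should acylate the primary alcohol through the carbodiimide-activated acid, while low temperature and only catalytic DMAP keep the β,γ-double bond out of conjugation and the primary bromide stays inert.

**Step 3**
Reactants: 5 28-bromooctacosyl but-3-enoate
Product: 7 oxacyclotritriacontan-2-one (32-dotriacontanolide), via alkylborane 6 (not isolated)
Conditions: 9-BBN-H (1.1 equiv), THF, 0 °C to rt; then syringe-pump addition to Pd(OAc)2 (20 mol%), PCy3 (40 mol%), K3PO4·H2O (3 equiv), THF, 40 °C, ca. 2 mM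
Reagents that add atoms: none
Why: Proposed new method: anti-Markovnikov hydroboration of the terminal alkene of 5 by 9-BBN-H should place boron on C4 (ester and bromide untouched) to give 6, after which SN2-type oxidative addition of the C5–Br bond to zerovalent palladium carrying PCy3 gives a trans alkyl bromide complex of divalent palladium that is slow to undergo β-hydride elimination, the hydroxide-activated borate at the other chain end transmetallates intramolecularly, and reductive elimination forms the C4–C5 sp3–sp3 bond. The closest known reaction type is the intermolecular Pd(OAc)2/PCy3-catalysed Suzuki–Miyaura coupling of B-alkyl-9-BBN reagents with unactivated primary alkyl bromides, which tolerates esters, together with B-alkyl Suzuki–Miyaura macrocyclisations onto alkenyl halides. The only ring, the 33-membered lactone, is closed head-to-tail through a 34-membered palladacycle, a strain-free closure of a flexible polymethylene chain with no exo or endo alternative. No stereocentre is formed. The step needs ring closure to win over intermolecular coupling, β-hydride elimination and protodeboronation; pseudo-high dilution by slow addition, the bulky electron-rich PCy3 ligand and the unhindered primary–primary pair (C4 three carbons from the carbonyl, C5 in the plain chain) are expected to secure this.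

**Compound list**
1 | 15-hydroxypentadecanoic acid | OCCCCCCCCCCCCCCC(=O)O | starting material
2 | 15-bromopentadecanoic acid | BrCCCCCCCCCCCCCCC(=O)O | starting material
3 | 28-bromooctacosan-1-ol | OCCCCCCCCCCCCCCCCCCCCCCCCCCCCBr | intermediate
4 | but-3-enoic acid (vinylacetic acid) | C=CCC(=O)O | starting material
5 | 28-bromooctacosyl but-3-enoate | C=CCC(=O)OCCCCCCCCCCCCCCCCCCCCCCCCCCCCBr | intermediate
6 | 28-bromooctacosyl 4-(9-borabicyclo[3.3.1]nonan-9-yl)butanoate | BrCCCCCCCCCCCCCCCCCCCCCCCCCCCCOC(=O)CCCB1C2CCCC1CCC2 | intermediate (not isolated)
7 | oxacyclotritriacontan-2-one (32-dotriacontanolide) | O=C1CCCCCCCCCCCCCCCCCCCCCCCCCCCCCCCO1 | target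
8 | pent-4-enoic acid | C=CCCC(=O)O | starting material (used only in a fallback)
9 | 12-bromododecan-1-ol | OCCCCCCCCCCCCBr | starting material (used only in a fallback)
10 | 1,16-dibromohexadecane | BrCCCCCCCCCCCCCCCCBr | starting material (used only in a fallback)

Total step count: 3. Longest linear sequence: 3 steps (1 and 2 → 3 → 5 → 7).

**Steps most likely to fail**

1. Step 3 (carries the new method). Ring closure may lose to intermolecular coupling giving oligomers, to β-hydride elimination of the alkylpalladium bromide, or to slow oxidative addition at high dilution followed by protodeboronation. The fallback uses known chemistry, sets out from 3 and comes back at 7. Heating 3 with PPh3 (MeCN, reflux) would give (28-hydroxyoctacosyl)triphenylphosphonium bromide F1. Double deprotonation (KOtBu, 2.2 equiv, THF) would give the ylide potassium 28-(triphenylphosphoranylidene)octacosan-1-olate F2, and a Wittig reaction with formaldehyde (cracked paraformaldehyde) should give nonacos-28-en-1-ol F3. Steglich esterification with 8 (DCC, DMAP, CH2Cl2–THF) would give nonacos-28-en-1-yl pent-4-enoate F4. Ring-closing metathesis (second-generation Grubbs catalyst, Ti(OiPr)4 as additive against carbonyl chelation, CH2Cl2, 40 °C, ca. 1 mM) should close the same C4–C5 bond as the alkene (E)-oxacyclotritriacont-5-en-2-one F5, with the Z isomer expected alongside. Hydrogenation (H2, palladium on carbon, EtOAc, rt) would converge both isomers on 7.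

2. Step 1. Statistical homocoupling, passivation of the anode by waxy long-chain products and two-electron over-oxidation to cation-derived products may erode the cross-coupling. The fallback sets out from 9 and 10 and comes back at 3. Protection of 9 (3,4-dihydro-2H-pyran, PPTS, CH2Cl2) would give 2-[(12-bromododecyl)oxy]tetrahydro-2H-pyran F6. Magnesium in THF would convert it into [12-(tetrahydro-2H-pyran-2-yloxy)dodecyl]magnesium bromide F7. Li2CuCl4-catalysed coupling with an excess of 10 (THF, −10 °C to rt) should give 2-[(28-bromooctacosyl)oxy]tetrahydro-2H-pyran F8. PPTS in MeOH–THF (50 °C) would then release 3.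

3. Step 2. Base-mediated migration of the β,γ-double bond into conjugation (through a vinylketene or dienolate from the activated acid) and N-acylurea formation may compete with acylation. The fallback sets out from 3 and 4 and comes back at 5 with no new compound. A Mitsunobu esterification (PPh3, DIAD, THF, 0 °C to rt) activates the alcohol carbon of 3 instead of the acyl carbon of 4, so the carboxylate acts only as nucleophile and no enolisable acyl-activated species is formed.

**Further compounds**
F1 | step 3 | (28-hydroxyoctacosyl)triphenylphosphonium bromide | OCCCCCCCCCCCCCCCCCCCCCCCCCCCC[P+](c1ccccc1)(c1ccccc1)c1ccccc1.[Br-]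
F2 | step 3 | potassium 28-(triphenylphosphoranylidene)octacosan-1-olate | [K+].[O-]CCCCCCCCCCCCCCCCCCCCCCCCCCCC=P(c1ccccc1)(c1ccccc1)c1ccccc1
F3 | step 3 | nonacos-28-en-1-ol | OCCCCCCCCCCCCCCCCCCCCCCCCCCCC=C
F4 | step 3 | nonacos-28-en-1-yl pent-4-enoate | C=CCCC(=O)OCCCCCCCCCCCCCCCCCCCCCCCCCCCC=C
F5 | step 3 | (E)-oxacyclotritriacont-5-en-2-one | O=C1CC/C=C/CCCCCCCCCCCCCCCCCCCCCCCCCCCO1
F6 | step 1 | 2-[(12-bromododecyl)oxy]tetrahydro-2H-pyran | BrCCCCCCCCCCCCOC1CCCCO1
F7 | step 1 | [12-(tetrahydro-2H-pyran-2-yloxy)dodecyl]magnesium bromide | Br[Mg]CCCCCCCCCCCCOC1CCCCO1
F8 | step 1 | 2-[(28-bromooctacosyl)oxy]tetrahydro-2H-pyran | BrCCCCCCCCCCCCCCCCCCCCCCCCCCCCOC1CCCCO1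
F0 | step 2 | none | none
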